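**Retrosynthetic overview**
1. Feature used: on the cyclohexane ring (C5–C10) the C10 vinyl group (C1=C2), O9 and O8 all lie on the α face. O9/O8 is the cis-diol O4/O3 of (−)-quinic acid, so C1 can be passed from O9 to the neighbouring C10.
2. Late cuts: the O9 silyl ether, the C3 methylene (aldehyde Mannich–elimination), the C15 aldehyde (ozonolysis of a C5 prenyl group), the O6 angelate and the C13 methylene.
3. The γ-lactone (O8–C12–C11–C7–C8) comes from a C7 acetate chain. C7 and then C5 are alkylated through enolates of the C6 ketone, which is then reduced to the axial 6β-alcohol.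
4. The vinyl group comes from C1 by Tamao oxidation, oxidation to the aldehyde and Wittig reaction. C10–C1 is made by 5-exo closure of the radical O9–SiMe2–CH2• onto C10 of the C6 enone.
5. Ring order: carbocycle (from quinic acid), temporary 1,2-oxasilolane (closed in step 10, opened in step 11), γ-lactone (step 17).

Key step: step 10

Remark: from compound 6 on, the elemane numbering of the target is used. β is the ring face that carries the C10 methyl (C14) in the target and α is the other face. Quinic acid C1, C2, C3, C4, C5, C6 become C6, C7, C8, C9, C10, C5.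

**Step 1**
Reactants: 1 (−)-quinic acid
Product: 2 3,4-O-isopropylidene-1,5-quinide
Conditions: Me2C(OMe)2, TsOH·H2O (cat.), acetone, reflux
Reagents that add atoms: 2,2-dimethoxypropane, COC(C)(C)OC
Why: Acid-catalysed transketalisation takes up the only cis-vicinal diol (O3/O4) while the carboxyl group lactonises onto the cis 5-OH, and no stereocentre is touched.

**Step 2**
Reactants: 2 3,4-O-isopropylidene-1,5-quinide
Product: 3 1-(hydroxymethyl)-3,4-O-isopropylidenecyclohexane-1,3,4,5-tetrol (quinic numbering; configuration of 1)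
Conditions: NaBH4, EtOH, 0 °C → rt
Reagents that add atoms: none
Why: Hydride reduction of the strained α-hydroxy γ-lactone to the primary alcohol proceeds with borohydride in ethanol and leaves the ketal intact.

**Step 3**
Reactants: 3 triol
Product: 4 5-hydroxy-3,4-(isopropylidenedioxy)cyclohexanone (quinic numbering; C3, C4, C5 as in 1)
Conditions: NaIO4, H2O, 0 °C → rt
Reagents that add atoms: none
Why: Periodate glycol cleavage acts on the only free vicinal diol (C1–OH/CH2OH) and turns C1 into the ketone.

**Step 4**
Reactants: 4 β-hydroxy ketone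
Product: 6 (4S,5R)-4,5-(isopropylidenedioxy)cyclohex-2-en-1-one, via mesylate 5 (not isolated)
Conditions: MsCl, Et3N, CH2Cl2, 0 °C
Reagents that add atoms: methanesulfonyl chloride, CS(=O)(=O)Cl (atoms kept only in 5)
Why: Mesylation of the β-hydroxy ketone is followed by E1cB elimination, in which the sulfonate leaves far more readily than the ketal oxygen on the other β-carbon.

**Step 5**
Reactants: 6 enone acetonide
Product: 7 10β-methyl-8α,9α-(isopropylidenedioxy)-6-(trimethylsilyloxy)cyclohex-5-ene
Conditions: MeLi, CuI, Et2O, 0 °C; then Me3SiCl, 6, −78 °C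
Reagents that add atoms: methyllithium, [Li]C; chlorotrimethylsilane, C[Si](C)(C)Cl
Why: Gilman cuprate 1,4-addition places the methyl on C10 anti to the dioxolane (this centre is erased in step 6), and the in situ silyl trap fixes the C5=C6 enolate before it can equilibrate and expel O8.

**Step 6**
Reactants: 7 silyl enol ether
Product: 8 (4S,5R)-4,5-(isopropylidenedioxy)-3-methylcyclohex-2-en-1-one
Conditions: Pd(OAc)2 (1 equiv), MeCN, rt
Reagents that add atoms: none
Why: In the Saegusa–Ito oxidation the palladium enolate at C5 has only the C10 hydrogen available for β-hydride elimination, so the C5=C10 enone forms regiospecifically.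

**Step 7**
Reactants: 8 methyl enone acetonide
Product: 9 (4S,5R)-4,5-dihydroxy-3-methylcyclohex-2-en-1-one
Conditions: CF3CO2H–H2O (4:1), CH2Cl2, 0 °C
Reagents that add atoms: none
Why: Cold aqueous acid hydrolyses the ketal, as is routine for polyhydroxylated cyclohexenones, and is too mild to dehydrate the diol to a phenol.

**Step 8**
Reactants: 9 diol
Product: 10 (4S,5R)-5-(tert-butyldimethylsilyloxy)-4-hydroxy-3-methylcyclohex-2-en-1-one (O8 silylated; O9 free)
Conditions: TBSCl (1.05 equiv), imidazole, DMF, −20 → 0 °C
Reagents that add atoms: tert-butylchlorodimethylsilane, CC(C)(C)[Si](C)(C)Cl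
Why: Sterically controlled monosilylation should favour the equatorial 8-OH next to a CH2 over the pseudoaxial 9-OH wedged between C8 and the methyl-bearing C10, and imidazole-mediated silyl migration would lead to the same less hindered oxygen.

**Step 9**
Reactants: 10 mono-TBS enone; 11 (bromomethyl)chlorodimethylsilane
Product: 12 (4S,5R)-4-[(bromomethyl)dimethylsilyloxy]-5-(tert-butyldimethylsilyloxy)-3-methylcyclohex-2-en-1-one
Conditions: 11, Et3N, 4-(dimethylamino)pyridine (cat.), CH2Cl2, 0 °C
Reagents that add atoms: (bromomethyl)chlorodimethylsilane 11, C[Si](C)(Cl)CBr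
Why: Silyl ether formation with a small dimethylsilyl chloride reaches even the hindered 9-OH under mild amine conditions that do not enolise the enone.

**Step 10**
Reactants: 12 bromomethylsilyl ether
Product: 13 cis-fused 7-(tert-butyldimethylsilyloxy)-2,2,3a-trimethylhexahydro-1,2-benzoxasilol-5-one (C10: C14 β and C1 α; Si bridges C1 and 9α-O; 8α-OTBS; C6 ketone)
Conditions: Bu3SnH + 2,2'-azobis(2-methylpropionitrile) (cat.) by syringe pump, PhH (0.01 M), 80 °C
Reagents that add atoms: none
Why: Bu3Sn• abstracts bromine from 12, the nucleophilic α-silyl radical at C1 adds to C10 (the electrophilic β-carbon of the C6 enone), and the resulting C5 α-keto radical takes hydrogen from Bu3SnH to carry the chain; this is a Nishiyama–Stork silicon-tethered radical cyclisation, whose closest known use is the delivery of one carbon from (bromomethyl)dimethylsilyl ethers of cyclic allylic alcohols to a fully substituted ring carbon. The one ring that closes, the 1,2-oxasilolane C1–Si–O–C9–C10, forms in the 5-exo-trig mode. The only new stereocentre, C10, is set by the tether, because the O–Si–C chain anchored on the 9α oxygen can reach C10 only from the α face and can only give a cis-fused bicycle, so C1 ends α (cis to O9) and C14 β. Regioselectivity for C10 over C5 is needed because C10 is the more substituted alkene carbon, and it is secured by the polarity match with the enone β-carbon, by the gain of a carbonyl-stabilised radical and by the bridged bicyclo[3.3.1] frame that 6-endo attack at C5 would have to build. Premature reduction of the C–Br bond is suppressed by keeping the stannane concentration low through slow addition at high dilution. The 8α-OTBS group, the ketone and the C8/C9 stereocentres are inert under these neutral conditions.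

**Step 11**
Reactants: 13 oxasilolane ketone
Product: 14 keto diol (10α-CH2OH; 10β-CH3; 9α-OH; 8α-OTBS; C6 ketone)
Conditions: 30% H2O2, KF, KHCO3, THF–MeOH, rt
Reagents that add atoms: hydrogen peroxide, OO
Why: Tamao–Kumada oxidation replaces the C1–Si bond of the strained alkoxysilane by C1–OH and frees O9, and the bicarbonate medium is mild enough for the TBS ether and the β-silyloxy ketone.

**Step 12**
Reactants: 14 keto diol
Product: 15 hydroxy keto aldehyde (10α-CHO; 9α-OH; 8α-OTBS; C6 ketone)
Conditions: 2,2,6,6-tetramethylpiperidine-1-oxyl (TEMPO, cat.), PhI(OAc)2, CH2Cl2, rt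
Reagents that add atoms: none
Why: Oxoammonium-catalysed oxidation is selective for the primary alcohol over the hindered axial 9-OH, and its weakly acidic medium avoids retro-aldol cleavage of the non-enolisable β-hydroxy aldehyde.

**Step 13**
Reactants: 15 hydroxy keto aldehyde
Product: 16 9α-O-triethylsilyl keto aldehyde
Conditions: Et3SiOTf, 2,6-lutidine, CH2Cl2, −78 °C
Reagents that add atoms: triethylsilyl trifluoromethanesulfonate, CC[Si](CC)(CC)OS(=O)(=O)C(F)(F)F
Why: Silyl triflate with a hindered pyridine base caps the hindered 9-OH at low temperature without enol silane formation, which removes the alkoxide that could trigger retro-aldol in step 14.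

**Step 14**
Reactants: 16 keto aldehyde
Product: 17 10α-vinyl ketone (10β-CH3; 9α-OTES; 8α-OTBS; C6 ketone)
Conditions: Ph3PCH3Br, KN(SiMe3)2, THF, 0 °C; ylide (1 equiv) added to 16, −78 → −30 °C
Reagents that add atoms: methyltriphenylphosphonium bromide, C[P+](c1ccccc1)(c1ccccc1)c1ccccc1.[Br-]
Why: In the Wittig methylenation an aldehyde forms its oxaphosphetane far faster than a ketone at −78 °C, so one equivalent of ylide added slowly should convert only the C1 aldehyde and spare the C6 ketone, which is shielded by the axial C14 and neopentyl C5.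

**Step 15**
Reactants: 17 vinyl ketone; 18 methyl bromoacetate
Product: 20 7β-(methoxycarbonylmethyl) ketone (8α-OTBS; 9α-OTES; 10α-vinyl), via lithium enolate 19 (not isolated)
Conditions: LiN(i-Pr)2, THF, −78 °C; 18, DMPU, −78 → −40 °C
Reagents that add atoms: methyl bromoacetate 18, COC(=O)CBr; lithium diisopropylamide, [Li+].CC(C)[N-]C(C)C (lithium kept only in 19)
Why: In this kinetic enolate alkylation the amide base takes a C7 proton rather than one of neopentyl C5, the equatorial C8–O bond lies near the nodal plane of enolate 19 so β-elimination is slow in the cold, and the halide enters anti to 8α-OTBS and axial 9α-OTES to give the equatorial 7β chain, which is also the thermodynamic epimer.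

**Step 16**
Reactants: 20 keto ester; 21 1-bromo-3-methylbut-2-ene (prenyl bromide)
Product: 23 5β-prenyl-7β-(methoxycarbonylmethyl) ketone, via lithium enolate 22 (not isolated)
Conditions: LiN(i-Pr)2, THF, −78 °C; 21, DMPU, −78 → −10 °C; then 1,8-diazabicyclo[5.4.0]undec-7-ene (cat.), PhMe, rt
Reagents that add atoms: prenyl bromide 21, CC(C)=CCBr; lithium diisopropylamide, [Li+].CC(C)[N-]C(C)C (lithium kept only in 22)
Why: In this second kinetic enolate alkylation C7 is now a methine and ketone protons are removed before ester protons, so the base takes a C5 proton, the reactive allylic bromide alkylates the hindered enolate as in the trapping of 3,3-disubstituted cyclohexanone enolates with allylic halides, and the amidine base converts any 5α epimer (prenyl syn-axial to 9α-OTES) to the equatorial 5β product because C5 remains α to the ketone.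

**Step 17**
Reactants: 23 bis-silyl keto ester
Product: 25 trans-fused 8α,12-lactone ketone carrying free 9α-OH, via dihydroxy ester 24 (not isolated)
Conditions: 48% aq HF, MeCN, 0 °C → rt; then pyridinium p-toluenesulfonate (cat.), PhMe, 50 °C
Reagents that add atoms: none
Why: Acidic desilylation frees O8 and O9 without ever forming a β-alkoxide (so no retro-aldol or E1cB), and the equatorial 8α-OH closes onto the equatorial 7β acetate chain by acid-catalysed 5-exo-trig lactonisation, the axial 9α-OH being unable to reach the ester.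

**Step 18**
Reactants: 25 hydroxy keto lactone
Product: 26 9α-O-triethylsilyl keto lactone
Conditions: Et3SiOTf, 2,6-lutidine, CH2Cl2, −78 → 0 °C
Reagents that add atoms: triethylsilyl trifluoromethanesulfonate, CC[Si](CC)(CC)OS(=O)(=O)C(F)(F)F
Why: This silylates the only free hydroxyl, and the ketone now has only hindered methine α-carbons and does not form an enol silane with lutidine.

**Step 19**
Reactants: 26 keto lactone
Product: 27 6β-alcohol (axial OH; 5β-prenyl; 8α,12-lactone; 9α-OTES)
Conditions: LiBH(s-Bu)3, THF, −78 °C; AcOH, −78 °C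
Reagents that add atoms: none
Why: In the chair locked by the trans-lactone the β face of C6 is closed by the syn-axial C14 methyl, so the hindered hydride attacks along the equatorial α trajectory and sets the axial 6β-OH, and the cold acid quench protonates the alkoxide before it can attack the lactone carbonyl.

**Step 20**
Reactants: 27 6β-alcohol
Product: 28 6β-O-trimethylsilyl ether
Conditions: Me3SiOTf, 2,6-lutidine, CH2Cl2, −78 → 0 °C
Reagents that add atoms: trimethylsilyl trifluoromethanesulfonate, C[Si](C)(C)OS(=O)(=O)C(F)(F)F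
Why: The smallest silyl triflate can still reach the crowded axial hydroxyl, and this masking keeps a 6-alkoxide from forming next to the lactone in step 21.

**Step 21**
Reactants: 28 silylated lactone
Product: 32 α-methylene lactone (C11=C13; 6β-OTMS; 9α-OTES), via lactone enolate 29 (not isolated), via Mannich base 30 (not isolated), via methiodide 31 (not isolated)
Conditions: LiN(i-Pr)2, THF, −78 °C; Me2N=CH2 I, −78 °C → rt; MeI, CH2Cl2, rt; aq NaHCO3, CH2Cl2, rt
Reagents that add atoms: Eschenmoser's salt, C=[N+](C)C.[I-]; iodomethane, CI (atoms kept only in 31); lithium diisopropylamide, [Li+].CC(C)[N-]C(C)C (lithium kept only in 29)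
Why: Lactone α-methylenation by Mannich reaction, quaternisation and Hofmann-type elimination is applied to a substrate whose only acidic C–H bonds are those at C11, and the transient C11 stereocentre is destroyed again.

**Step 22**
Reactants: 32 bis-silyl α-methylene lactone
Product: 33 6β-hydroxy α-methylene lactone (9α-OTES kept)
Conditions: pyridinium p-toluenesulfonate (cat.), MeOH–CH2Cl2, 0 °C
Reagents that add atoms: none
Why: Acid-catalysed methanolysis distinguishes the silyl groups by their intrinsic lability, the trimethylsilyl ether being cleaved well before the triethylsilyl ether on the neopentyl axial O9.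

**Step 23**
Reactants: 33 6β-alcohol; 34 angelic acid
Product: 36 6β-angelate (5β-prenyl; 9α-OTES), via mixed anhydride 35 (not isolated)
Conditions: 34, 2,4,6-Cl3C6H2COCl, Et3N, PhMe, rt; then 33, 80 °C
Reagents that add atoms: angelic acid 34, C/C=C(/C)C(=O)O; 2,4,6-trichlorobenzoyl chloride, O=C(Cl)c1c(Cl)cc(Cl)cc1Cl (atoms kept only in 35)
Why: Yamaguchi-type mixed-anhydride esterification run without a nucleophilic pyridine catalyst is the established way to transfer the (Z)-2-methylbut-2-enoyl group to hindered alcohols without Z-to-E isomerisation, and O6 is the only free hydroxyl.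

**Step 24**
Reactants: 36 prenyl angelate
Product: 38 C15 aldehyde (5β-CH2CHO), via secondary ozonide 37 (not isolated)
Conditions: O3, CH2Cl2, −78 °C (Sudan Red 7B end point); Me2S, −78 °C → rt
Reagents that add atoms: ozone, [O-][O+]=O
Why: Ozone is electrophilic and consumes the electron-rich trisubstituted prenyl alkene first, as in the selective cleavage of 1,6-dienes of the citronellene type, before the neopentyl monosubstituted vinyl group and the two electron-poor conjugated alkenes.

**Step 25**
Reactants: 38 aldehyde
Product: 40 9α-O-triethylsilyl ether of the target (C4=C3 enal), via Mannich base 39 (not isolated)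
Conditions: Me2N=CH2 I, Et3N, CH2Cl2, rt
Reagents that add atoms: Eschenmoser's salt, C=[N+](C)C.[I-]
Why: Aldehyde α-methylenation by Mannich reaction and spontaneous β-elimination of dimethylamine acts on C4, the only enolisable position left, under conditions mild enough for the angelate and the α-methylene lactone.

**Step 26**
Reactants: 40 silyl ether
Product: 41 target CNP0277836.2
Conditions: HF·pyridine, pyridine, THF, 0 °C → rt
Reagents that add atoms: none
Why: Buffered fluoride-mediated desilylation removes the last protecting group without base, so the enal, the α-methylene lactone and the Z-configured angelate are preserved.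

**Compound list**
1 | (−)-quinic acid | C1[C@H]([C@H]([C@@H](C[C@@]1(C(=O)O)O)O)O)O | starting material
2 | 3,4-O-isopropylidene-1,5-quinide | O=C1O[C@@H]2C[C@@]1(O)C[C@H]3OC(C)(C)O[C@@H]23 | intermediate
3 | 1-(hydroxymethyl)-3,4-O-isopropylidenecyclohexane-1,3,4,5-tetrol | OC[C@@]1(O)C[C@@H](O)[C@@H]2OC(C)(C)O[C@@H]2C1 | intermediate
4 | 5-hydroxy-3,4-(isopropylidenedioxy)cyclohexanone | O=C1C[C@@H](O)[C@@H]2OC(C)(C)O[C@@H]2C1 | intermediate
5 | 5-O-mesylate of 4 (not isolated) | O=C1C[C@@H](OS(C)(=O)=O)[C@@H]2OC(C)(C)O[C@@H]2C1 | intermediate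
6 | (4S,5R)-4,5-(isopropylidenedioxy)cyclohex-2-en-1-one | O=C1C=C[C@@H]2OC(C)(C)O[C@@H]2C1 | intermediate
7 | 10β-methyl C5=C6 trimethylsilyl enol ether acetonide | C[C@H]1[C@@H]2OC(C)(C)O[C@@H]2CC(O[Si](C)(C)C)=C1 | intermediate
8 | (4S,5R)-4,5-(isopropylidenedioxy)-3-methylcyclohex-2-en-1-one | CC1=CC(=O)C[C@H]2OC(C)(C)O[C@@H]12 | intermediate
9 | (4S,5R)-4,5-dihydroxy-3-methylcyclohex-2-en-1-one | CC1=CC(=O)C[C@@H](O)[C@H]1O | intermediate
10 | (4S,5R)-5-(tert-butyldimethylsilyloxy)-4-hydroxy-3-methylcyclohex-2-en-1-one | CC1=CC(=O)C[C@@H](O[Si](C)(C)C(C)(C)C)[C@H]1O | intermediate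
11 | (bromomethyl)chlorodimethylsilane | C[Si](C)(Cl)CBr | starting material
12 | 9-O-(bromomethyl)dimethylsilyl, 8-O-TBS 3-methylcyclohexenone (key-step precursor) | CC1=CC(=O)C[C@@H](O[Si](C)(C)C(C)(C)C)[C@H]1O[Si](C)(C)CBr | intermediate
13 | cis-fused oxasilolane cyclohexanone with quaternary C10 (key-step product) | C[C@@]12C[Si](C)(C)O[C@@H]1[C@H](O[Si](C)(C)C(C)(C)C)CC(=O)C2 | intermediate
14 | keto diol (10α-CH2OH, 9α-OH, 8α-OTBS) | C[C@@]1(CO)[C@H](O)[C@H](O[Si](C)(C)C(C)(C)C)CC(=O)C1 | intermediate
15 | hydroxy keto aldehyde (10α-CHO, 9α-OH) | C[C@@]1(C=O)[C@H](O)[C@H](O[Si](C)(C)C(C)(C)C)CC(=O)C1 | intermediate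
16 | 9α-OTES keto aldehyde | C[C@@]1(C=O)[C@H](O[Si](CC)(CC)CC)[C@H](O[Si](C)(C)C(C)(C)C)CC(=O)C1 | intermediate
17 | 10α-vinyl ketone (9α-OTES, 8α-OTBS) | C=C[C@]1(C)[C@H](O[Si](CC)(CC)CC)[C@H](O[Si](C)(C)C(C)(C)C)CC(=O)C1 | intermediate
18 | methyl bromoacetate | COC(=O)CBr | starting material
19 | C6=C7 lithium enolate of 17 (not isolated) | C=C[C@]1(C)[C@H](O[Si](CC)(CC)CC)[C@H](O[Si](C)(C)C(C)(C)C)C=C(O[Li])C1 | intermediate
20 | 7β-(methoxycarbonylmethyl) ketone | C=C[C@]1(C)[C@H](O[Si](CC)(CC)CC)[C@H](O[Si](C)(C)C(C)(C)C)[C@@H](CC(=O)OC)C(=O)C1 | intermediate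
21 | 1-bromo-3-methylbut-2-ene (prenyl bromide) | CC(C)=CCBr | starting material
22 | C5=C6 lithium enolate of 20 (not isolated) | C=C[C@]1(C)[C@H](O[Si](CC)(CC)CC)[C@H](O[Si](C)(C)C(C)(C)C)[C@@H](CC(=O)OC)C(O[Li])=C1 | intermediate
23 | 5β-prenyl-7β-(methoxycarbonylmethyl) ketone | C=C[C@]1(C)[C@H](O[Si](CC)(CC)CC)[C@H](O[Si](C)(C)C(C)(C)C)[C@@H](CC(=O)OC)C(=O)[C@H]1CC=C(C)C | intermediate
24 | 8α,9α-dihydroxy keto ester (not isolated) | C=C[C@]1(C)[C@H](O)[C@H](O)[C@@H](CC(=O)OC)C(=O)[C@H]1CC=C(C)C | intermediate
25 | trans-8α,12-lactone ketone, 9α-OH | C=C[C@]1(C)[C@H](O)[C@@H]2OC(=O)C[C@H]2C(=O)[C@H]1CC=C(C)C | intermediate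
26 | 9α-OTES keto lactone | C=C[C@]1(C)[C@H](O[Si](CC)(CC)CC)[C@@H]2OC(=O)C[C@H]2C(=O)[C@H]1CC=C(C)C | intermediate
27 | 6β-hydroxy lactone | C=C[C@]1(C)[C@H](O[Si](CC)(CC)CC)[C@@H]2OC(=O)C[C@H]2[C@@H](O)[C@H]1CC=C(C)C | intermediate
28 | 6β-OTMS lactone | C=C[C@]1(C)[C@H](O[Si](CC)(CC)CC)[C@@H]2OC(=O)C[C@H]2[C@@H](O[Si](C)(C)C)[C@H]1CC=C(C)C | intermediate
29 | lithium enolate of lactone 28 (not isolated) | C=C[C@]1(C)[C@H](O[Si](CC)(CC)CC)[C@@H]2OC(O[Li])=C[C@H]2[C@@H](O[Si](C)(C)C)[C@H]1CC=C(C)C | intermediate
30 | 11-(dimethylaminomethyl) lactone, C11 configuration of no consequence (not isolated) | C=C[C@]1(C)[C@H](O[Si](CC)(CC)CC)[C@@H]2OC(=O)C(CN(C)C)[C@H]2[C@@H](O[Si](C)(C)C)[C@H]1CC=C(C)C | intermediate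
31 | methiodide of 30 (not isolated) | C=C[C@]1(C)[C@H](O[Si](CC)(CC)CC)[C@@H]2OC(=O)C(C[N+](C)(C)C)[C@H]2[C@@H](O[Si](C)(C)C)[C@H]1CC=C(C)C.[I-] | intermediate
32 | α-methylene lactone, 6β-OTMS, 9α-OTES | C=C[C@]1(C)[C@H](O[Si](CC)(CC)CC)[C@@H]2OC(=O)C(=C)[C@H]2[C@@H](O[Si](C)(C)C)[C@H]1CC=C(C)C | intermediate
33 | α-methylene lactone, 6β-OH, 9α-OTES | C=C[C@]1(C)[C@H](O[Si](CC)(CC)CC)[C@@H]2OC(=O)C(=C)[C@H]2[C@@H](O)[C@H]1CC=C(C)C | intermediate
34 | angelic acid, (Z)-2-methylbut-2-enoic acid | C/C=C(/C)C(=O)O | starting material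
35 | angelic 2,4,6-trichlorobenzoic anhydride (not isolated) | C/C=C(/C)C(=O)OC(=O)c1c(Cl)cc(Cl)cc1Cl | intermediate
36 | 6β-angelate, 5β-prenyl, 9α-OTES | C=C[C@]1(C)[C@H](O[Si](CC)(CC)CC)[C@@H]2OC(=O)C(=C)[C@H]2[C@@H](OC(=O)/C(C)=C\C)[C@H]1CC=C(C)C | intermediate
37 | secondary ozonide of the prenyl alkene, mixture at the ozonide CH (not isolated) | C=C[C@]1(C)[C@H](O[Si](CC)(CC)CC)[C@@H]2OC(=O)C(=C)[C@H]2[C@@H](OC(=O)/C(C)=C\C)[C@H]1CC3OOC(C)(C)O3 | intermediate
38 | 5β-(2-oxoethyl) angelate | C=C[C@]1(C)[C@H](O[Si](CC)(CC)CC)[C@@H]2OC(=O)C(=C)[C@H]2[C@@H](OC(=O)/C(C)=C\C)[C@H]1CC=O | intermediate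
39 | 4-(dimethylaminomethyl) aldehyde, C4 configuration of no consequence (not isolated) | C=C[C@]1(C)[C@H](O[Si](CC)(CC)CC)[C@@H]2OC(=O)C(=C)[C@H]2[C@@H](OC(=O)/C(C)=C\C)[C@H]1C(CN(C)C)C=O | intermediate
40 | 9α-O-triethylsilyl ether of the target | C=C[C@]1(C)[C@H](O[Si](CC)(CC)CC)[C@@H]2OC(=O)C(=C)[C@H]2[C@@H](OC(=O)/C(C)=C\C)[C@H]1C(=C)C=O | intermediate
41 | CNP0277836.2 | C=C[C@]1(C)[C@H](O)[C@@H]2OC(=O)C(=C)[C@H]2[C@@H](OC(=O)/C(C)=C\C)[C@H]1C(=C)C=O | target

**Total step count:** 26. **Longest linear sequence:** 26 steps, from 1.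

**Steps most likely to fail**

1. **Step 16 (prenylation at C5).**
   - What may go wrong: C–C bond formation at an enolate carbon next to quaternary C10 is slow. That carbon is screened on one face by axial C14 and on the other by axial 9α-OTES. During the delay, proton exchange can move the enolate towards C7, with loss of silanolate from C8 or alkylation at the wrong carbon. The base equilibration of C5 carries the same elimination risk.
   - Fallback (sets out from 20, returns at 23): the small carbon is put on C5 first and the large piece is joined away from the crowded centre. Heating 20 with paraformaldehyde and N-methylanilinium trifluoroacetate in THF (Mannich–elimination α-methylenation) can act only at C5, the sole ketone α-carbon with two hydrogens, and gives the 5-methylene ketone F1. Copper-catalysed 1,4-addition of 2-methylprop-1-enylmagnesium bromide (CuBr·SMe2 cat., THF, −78 °C) then forms the new bond at the exposed CH2 terminus and gives the bromomagnesium enolate F2. Axial protonation of F2 from the α face with cold aqueous NH4Cl delivers 23.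

2. **Step 15 (acetate chain at C7).**
   - What may go wrong: the lithium enolate must survive long enough to be alkylated. Meanwhile β-elimination of the 8-silyloxy group, proton transfer leading to double alkylation, and partial deprotonation at C5 can all compete.
   - Fallback (sets out from 17, returns at 20): the polar alkylation is replaced by a neutral radical one. Enolate 19 is trapped at −78 °C with Me3SiCl as the C6–C7 trimethylsilyl enol ether F3. Et3B/air-initiated atom-transfer addition of methyl iodoacetate then sends the electrophilic •CH2CO2Me radical onto C7 of the electron-rich enol ether, anti to 8α-OTBS. This gives the 6-iodo-6-silyloxy adduct F4, which collapses to ketone 20.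

3. **Step 23 (angeloylation of O6).**
   - What may go wrong: the axial 6β-OH is syn-axial to C14 and flanked by two substituents, so acyl transfer may need prolonged heating. Under such heating, Z-to-E isomerisation of the acyl group and migration of the lactone acyl group from O8 to O6 become competitive.
   - Fallback (sets out from 33, returns at 36): the Z alkene is built on the molecule instead of being transferred. Alcohol 33 is esterified with 2-[bis(2,2,2-trifluoroethoxy)phosphoryl]propanoic acid (dicyclohexylcarbodiimide, 4-(dimethylamino)pyridine, CH2Cl2). This acid has no alkene geometry to lose, so full nucleophilic catalysis can be used, and it gives the 6β-phosphonopropanoate F5. Still–Gennari olefination of F5 with acetaldehyde (KN(SiMe3)2, 18-crown-6, THF, −78 °C) then gives the (Z)-2-methylbut-2-enoate 36.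

**Further compounds**
F1 | step 16 | 5-methylene ketone | C=C[C@]1(C)[C@H](O[Si](CC)(CC)CC)[C@H](O[Si](C)(C)C(C)(C)C)[C@@H](CC(=O)OC)C(=O)C1=C
F2 | step 16 | bromomagnesium enolate | C=C[C@]1(C)[C@H](O[Si](CC)(CC)CC)[C@H](O[Si](C)(C)C(C)(C)C)[C@@H](CC(=O)OC)C(O[Mg]Br)=C1CC=C(C)C
F3 | step 15 | C6–C7 trimethylsilyl enol ether | C=C[C@]1(C)[C@H](O[Si](CC)(CC)CC)[C@H](O[Si](C)(C)C(C)(C)C)C=C(O[Si](C)(C)C)C1
F4 | step 15 | 6-iodo-6-silyloxy adduct | C=C[C@]1(C)[C@H](O[Si](CC)(CC)CC)[C@H](O[Si](C)(C)C(C)(C)C)[C@@H](CC(=O)OC)C(I)(O[Si](C)(C)C)C1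
F5 | step 23 | 6β-phosphonopropanoate | C=C[C@]1(C)[C@H](O[Si](CC)(CC)CC)[C@@H]2OC(=O)C(=C)[C@H]2[C@@H](OC(=O)C(C)P(=O)(OCC(F)(F)F)OCC(F)(F)F)[C@H]1CC=C(C)C
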